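The flavonol is cut at C4–C4a and at the C3–O bond. Ring A has a single unsubstituted carbon ortho to O1 (C4a; C8 carries the methoxy), made nucleophilic by O5 and O7, and C3 of ring C needs an oxygen. A gold-catalysed alkyne oxidation exploits both: in one operation it converts an aryl 1-arylpropargyl ether into the 2-arylchroman-3-one, installing the C3 carbonyl and closing the pyran ring. The precursor is the ether of 2-methoxy-3,5-bis(methoxymethoxy)phenol with 1-(4-pivaloyloxyphenyl)prop-2-yn-1-ol; the 4'-oxygen stays an electron-poor pivalate until after ring closure. C4 is then oxidised through an enaminone, both prenyl groups go on together, and the acetals are removed last.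

Key step: step 7

Remark on stereochemistry: the target has no stereocentre, so no absolute configuration has to be set; the single sp3 centre of compounds 4 and 7–12 is racemic and becomes sp2 in step 9.

Remark on the precursor: the skeleton is the aryl 1-arylpropargyl ether; only the 4'-substituent is changed (pivalate in place of the prenyl ether). The acyloxy group makes the benzylic propargylic C–O bond harder to ionise, tolerates the peracid of step 5, and keeps prenyl alkenes away from gold carbene, peracid and periodate. C4 is oxidised through a handle that only a CH2 group can accept, because the C2 methine (α to O1 and to an aryl group) is also acidic and direct enolate oxygenation could go there.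

Step 1
Reactants: 1 4-hydroxybenzaldehyde
Product: 2 4-formylphenyl pivalate
Conditions: PivCl, Et3N, DMAP (cat.), CH2Cl2, 0 °C→rt
Reagents that add atoms: pivaloyl chloride, CC(C)(C)C(=O)Cl
Why: DMAP-catalysed O-acylation of the phenol should be clean because the aldehyde is inert to an acid chloride and amine base.

Step 2
Reactants: 2 4-formylphenyl pivalate; 3 ethynylmagnesium bromide
Product: 4 rac-4-(1-hydroxyprop-2-yn-1-yl)phenyl pivalate
Conditions: THF, −78→−20 °C; aq. NH4Cl
Reagents that add atoms: none
Why: Grignard 1,2-addition to the aldehyde at low temperature should outpace attack on the hindered aryl pivalate; the carbinol centre forms without control and is racemic, which is acceptable because this carbon later becomes sp2.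

Step 3
Reactants: 5 2,4,6-trihydroxybenzaldehyde
Product: 6 2-hydroxy-4,6-bis(methoxymethoxy)benzaldehyde
Conditions: MOMCl (2.2 equiv), i-Pr2NEt, CH2Cl2, 0 °C→rt
Reagents that add atoms: chloromethyl methyl ether, COCCl
Why: Regioselective O-alkylation (acetal protection) should cap only the 4- and 6-hydroxyls, because the 2-hydroxyl is held in a hydrogen bond to the formyl group.

Step 4
Reactants: 6 2-hydroxy-4,6-bis(methoxymethoxy)benzaldehyde; 4 rac-4-(1-hydroxyprop-2-yn-1-yl)phenyl pivalate
Product: 7 rac-4-{1-[2-formyl-3,5-bis(methoxymethoxy)phenoxy]prop-2-yn-1-yl}phenyl pivalate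
Conditions: PPh3, DIAD, THF, 0 °C→rt
Reagents that add atoms: none
Why: Mitsunobu etherification should work because the salicylaldehyde-type phenol is an acidic pronucleophile and the secondary propargylic alcohol, made less prone to ionise by the para acyloxy group, is displaced by SN2 (inversion is immaterial for a racemate).

Step 5
Reactants: 7 rac-4-{1-[2-formyl-3,5-bis(methoxymethoxy)phenoxy]prop-2-yn-1-yl}phenyl pivalate
Product: 9 rac-4-{1-[2-hydroxy-3,5-bis(methoxymethoxy)phenoxy]prop-2-yn-1-yl}phenyl pivalate, via aryl formate 8 (not isolated)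
Conditions: mCPBA, CH2Cl2, 0 °C→rt; aq. Na2S2O3 wash; then Et3N, MeOH, rt
Reagents that add atoms: 3-chloroperoxybenzoic acid, OOC(=O)c1cccc(Cl)c1
Why: In this Baeyer–Villiger (Dakin-type) oxidation the 2,4,6-trioxygenated aryl group migrates in preference to hydrogen to give the aryl formate, which amine-catalysed methanolysis should cleave far faster than the pivalate, while alkyne and acetals are inert to the peracid.

Step 6
Reactants: 9 rac-4-{1-[2-hydroxy-3,5-bis(methoxymethoxy)phenoxy]prop-2-yn-1-yl}phenyl pivalate
Product: 10 rac-4-{1-[2-methoxy-3,5-bis(methoxymethoxy)phenoxy]prop-2-yn-1-yl}phenyl pivalate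
Conditions: MeI, K2CO3, acetone, 40 °C
Reagents that add atoms: iodomethane, CI
Why: Williamson O-methylation of the only free phenol under aprotic carbonate conditions should neither cleave the pivalate nor deprotonate the alkyne.

Step 7
Reactants: 10 rac-4-{1-[2-methoxy-3,5-bis(methoxymethoxy)phenoxy]prop-2-yn-1-yl}phenyl pivalate
Product: 11 rac-4-[8-methoxy-5,7-bis(methoxymethoxy)-3-oxochroman-2-yl]phenyl pivalate
Conditions: Me4tBuXPhosAuNTf2 (5 mol %), 2,6-dichloropyridine N-oxide (1.3 equiv, slow addition), 1,2-dichloroethane, rt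
Reagents that add atoms: 2,6-dichloropyridine N-oxide, [O-][n+]1c(Cl)cccc1Cl
Why: Cationic gold activates the terminal alkyne, the N-oxide oxygen adds to the internal carbon (future C3) and N–O cleavage releases 2,6-dichloropyridine, leaving an α-oxo gold carbene on the terminal carbon (future C4). The closest known reaction type is the gold-catalysed N-oxide oxidation of aryl propargyl ethers to chroman-3-ones. Ring C closes in a six-membered Friedel–Crafts (SEAr) mode: the free ortho carbon of ring A attacks the carbene carbon with gold exocyclic (6-exo with respect to C=Au), and rearomatisation with protodeauration gives the C4 methylene. No stereocentre is created; C2 is carried over racemic from 10 and is erased in step 9. The step needs oxygen delivery to the internal carbon, which a terminal alkyne dictates, and closure at C4a only: C8 bears OMe, C4a is ortho to O1 and O5 and para to O7, and the ortho carbons of the pivaloyloxyphenyl ring are meta to their oxygen and too poor to close an indanone. Ionisation of the benzylic ether and a second oxidation of the carbene should be held back by the electron-poor pivalate, by an acid-free oxidant whose pyridine does not bind gold, and by the bulky ligand with slow N-oxide addition.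

Step 8
Reactants: 11 rac-4-[8-methoxy-5,7-bis(methoxymethoxy)-3-oxochroman-2-yl]phenyl pivalate
Product: 12 rac-4-{4-[(dimethylamino)methylidene]-8-methoxy-5,7-bis(methoxymethoxy)-3-oxochroman-2-yl}phenyl pivalate (alkene geometry not controlled)
Conditions: t-BuOCH(NMe2)2, toluene, 80 °C
Reagents that add atoms: tert-butoxybis(dimethylamino)methane, CN(C)C(OC(C)(C)C)N(C)C
Why: Aminomethylenation of a ketone with an amide acetal (enaminone formation) is regiospecific here because only the C4 methylene can lose two hydrogens to form the conjugated C=C, so the acidic C2 methine cannot divert it, and the alkene geometry is irrelevant since the bond is cleaved next.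

Step 9
Reactants: 12 rac-4-{4-[(dimethylamino)methylidene]-8-methoxy-5,7-bis(methoxymethoxy)-3-oxochroman-2-yl}phenyl pivalate
Product: 14 3-hydroxy-2-(4-hydroxyphenyl)-8-methoxy-5,7-bis(methoxymethoxy)-4H-chromen-4-one, via pivaloyl flavonol 13 (not isolated)
Conditions: NaIO4 (2.5 equiv), THF–H2O, 0 °C→rt; extractive work-up; then K2CO3, MeOH, rt
Reagents that add atoms: sodium periodate, [Na+].[O-]I(=O)(=O)=O
Why: Periodate cleavage of the electron-rich enaminone C=C (as for enamines) should give DMF and the chroman-3,4-dione, which tautomerises to its aromatic enol, the flavonol, making C2 sp2; carbonate in methanol then transesterifies the aryl pivalate while the acetals stay.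

Step 10
Reactants: 14 3-hydroxy-2-(4-hydroxyphenyl)-8-methoxy-5,7-bis(methoxymethoxy)-4H-chromen-4-one; 15 prenyl bromide (1-bromo-3-methylbut-2-ene, 2.5 equiv)
Product: 16 8-methoxy-5,7-bis(methoxymethoxy)-3-[(3-methylbut-2-en-1-yl)oxy]-2-{4-[(3-methylbut-2-en-1-yl)oxy]phenyl}-4H-chromen-4-one
Conditions: K2CO3, acetone, reflux
Reagents that add atoms: none
Why: Double Williamson etherification should be selective because the 3-OH enol and the 4'-phenol are the only free hydroxyls, and carbonate in acetone with an allylic bromide favours O- over C-alkylation.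

Step 11
Reactants: 16 8-methoxy-5,7-bis(methoxymethoxy)-3-[(3-methylbut-2-en-1-yl)oxy]-2-{4-[(3-methylbut-2-en-1-yl)oxy]phenyl}-4H-chromen-4-one
Product: 17 5,7-dihydroxy-8-methoxy-3-[(3-methylbut-2-en-1-yl)oxy]-2-{4-[(3-methylbut-2-en-1-yl)oxy]phenyl}-4H-chromen-4-one (5,7-dihydroxy-8-methoxy-3,4'-diprenyloxyflavone)
Conditions: HCl (cat., ca. 0.3 M), MeOH–THF, 0 °C→rt, stopped at full conversion
Reagents that add atoms: none
Why: Acid-catalysed acetal exchange with methanol should remove both MOM groups as dimethoxymethane (the 5-O-acetal assisted by the peri carbonyl), and dilute acid at low temperature for a short time should spare the two prenyl ethers.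

Compound list
1 | 4-hydroxybenzaldehyde | O=Cc1ccc(O)cc1 | starting material
2 | 4-formylphenyl pivalate | CC(C)(C)C(=O)Oc1ccc(C=O)cc1 | intermediate
3 | ethynylmagnesium bromide | C#C[Mg]Br | starting material
4 | rac-4-(1-hydroxyprop-2-yn-1-yl)phenyl pivalate | C#CC(O)c1ccc(OC(=O)C(C)(C)C)cc1 | intermediate
5 | 2,4,6-trihydroxybenzaldehyde | O=Cc1c(O)cc(O)cc1O | starting material
6 | 2-hydroxy-4,6-bis(methoxymethoxy)benzaldehyde | COCOc1cc(O)c(C=O)c(OCOC)c1 | intermediate
7 | rac-4-{1-[2-formyl-3,5-bis(methoxymethoxy)phenoxy]prop-2-yn-1-yl}phenyl pivalate | C#CC(Oc1cc(OCOC)cc(OCOC)c1C=O)c1ccc(OC(=O)C(C)(C)C)cc1 | intermediate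
8 | rac-4-{1-[2-(formyloxy)-3,5-bis(methoxymethoxy)phenoxy]prop-2-yn-1-yl}phenyl pivalate (aryl formate, not isolated) | C#CC(Oc1cc(OCOC)cc(OCOC)c1OC=O)c1ccc(OC(=O)C(C)(C)C)cc1 | intermediate
9 | rac-4-{1-[2-hydroxy-3,5-bis(methoxymethoxy)phenoxy]prop-2-yn-1-yl}phenyl pivalate | C#CC(Oc1cc(OCOC)cc(OCOC)c1O)c1ccc(OC(=O)C(C)(C)C)cc1 | intermediate
10 | rac-4-{1-[2-methoxy-3,5-bis(methoxymethoxy)phenoxy]prop-2-yn-1-yl}phenyl pivalate (key-step precursor) | C#CC(Oc1cc(OCOC)cc(OCOC)c1OC)c1ccc(OC(=O)C(C)(C)C)cc1 | intermediate
11 | rac-4-[8-methoxy-5,7-bis(methoxymethoxy)-3-oxochroman-2-yl]phenyl pivalate (key-step product) | O=C1Cc2c(OCOC)cc(OCOC)c(OC)c2OC1c1ccc(OC(=O)C(C)(C)C)cc1 | intermediate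
12 | rac-4-{4-[(dimethylamino)methylidene]-8-methoxy-5,7-bis(methoxymethoxy)-3-oxochroman-2-yl}phenyl pivalate (E/Z not controlled) | CN(C)C=C1C(=O)C(c2ccc(OC(=O)C(C)(C)C)cc2)Oc2c(OC)c(OCOC)cc(OCOC)c21 | intermediate
13 | 4-[3-hydroxy-8-methoxy-5,7-bis(methoxymethoxy)-4-oxo-4H-chromen-2-yl]phenyl pivalate (pivaloyl flavonol, not isolated) | COc1c(OCOC)cc(OCOC)c2c(=O)c(O)c(-c3ccc(OC(=O)C(C)(C)C)cc3)oc12 | intermediate
14 | 3-hydroxy-2-(4-hydroxyphenyl)-8-methoxy-5,7-bis(methoxymethoxy)-4H-chromen-4-one | COc1c(OCOC)cc(OCOC)c2c(=O)c(O)c(-c3ccc(O)cc3)oc12 | intermediate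
15 | prenyl bromide (1-bromo-3-methylbut-2-ene) | CC(C)=CCBr | starting material
16 | 8-methoxy-5,7-bis(methoxymethoxy)-3-[(3-methylbut-2-en-1-yl)oxy]-2-{4-[(3-methylbut-2-en-1-yl)oxy]phenyl}-4H-chromen-4-one | COc1c(OCOC)cc(OCOC)c2c(=O)c(OCC=C(C)C)c(-c3ccc(OCC=C(C)C)cc3)oc12 | intermediate
17 | 5,7-dihydroxy-8-methoxy-3,4'-diprenyloxyflavone | COc1c(O)cc(O)c2c(=O)c(OCC=C(C)C)c(-c3ccc(OCC=C(C)C)cc3)oc12 | target

Total step count: 11. Longest linear sequence: 10 steps (steps 1, 2 and 4–11, from 4-hydroxybenzaldehyde).

Steps most likely to fail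

Step 7. The benzylic propargylic C–O bond may ionise at the Lewis-acidic gold centre, or the carbene may be oxidised a second time before the arene traps it. The fallback forms the C4–C4a bond thermally without metal and brings in the C3 oxygen by hydroboration. It sets out from 10: heating in N,N-diethylaniline at about 190 °C should trigger the aryl propargyl ether Claisen rearrangement, 1,5-hydrogen shift and oxa-6π electrocyclisation to give the 2H-chromene rac-4-[8-methoxy-5,7-bis(methoxymethoxy)-2H-chromen-2-yl]phenyl pivalate F1. Hydroboration (BH3·THF, 0 °C; then NaBO3·4H2O) should place boron and then oxygen at C3, anti to the C2 aryl group, giving the 2,3-trans alcohol rac-4-[3-hydroxy-8-methoxy-5,7-bis(methoxymethoxy)chroman-2-yl]phenyl pivalate F2. Oxidation with DMP (NaHCO3, CH2Cl2) returns to the route at 11.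

Step 8. Condensation at C4 may be slow or incomplete because of crowding by the peri C5 acetal, and prolonged heating with liberated dimethylamine may start to remove the pivalate. The fallback uses a small electrophile in a condensation driven by enolate formation, which only the CH2 group can sustain. It sets out from 11: Claisen formylation (HCO2Et, NaH, THF, 0 °C→rt) should give the chelated enol rac-4-[(Z)-4-(hydroxymethylidene)-8-methoxy-5,7-bis(methoxymethoxy)-3-oxochroman-2-yl]phenyl pivalate F3, whose substituent points away from the peri acetal. Exchange with dimethylamine (Me2NH, THF, rt) converts the hydroxymethylidene into the aminomethylidene group and comes back to the route at 12.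

Step 11. Protic acid may ionise one of the allylic (prenyl) ethers before the slower 7-O-acetal is gone. The fallback exchanges the acetals for silyl ethers without protic acid and then removes silicon with fluoride. It sets out from 16: TESOTf with 2,2'-bipyridyl (CH2Cl2, 0 °C) should convert the aryl MOM ethers directly into the silyl ethers, giving 8-methoxy-3-[(3-methylbut-2-en-1-yl)oxy]-2-{4-[(3-methylbut-2-en-1-yl)oxy]phenyl}-5,7-bis(triethylsilyloxy)-4H-chromen-4-one F4. Desilylation with TBAF buffered with AcOH (THF, 0 °C) arrives at 17.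

Further compounds
F1 | step 7 | rac-4-[8-methoxy-5,7-bis(methoxymethoxy)-2H-chromen-2-yl]phenyl pivalate | COCOc1cc(OCOC)c2C=CC(c3ccc(OC(=O)C(C)(C)C)cc3)Oc2c1OC
F2 | step 7 | rac-4-[(2R*,3S*)-3-hydroxy-8-methoxy-5,7-bis(methoxymethoxy)chroman-2-yl]phenyl pivalate (2,3-trans, one enantiomer drawn) | COCOc1cc(OCOC)c2C[C@H](O)[C@@H](c3ccc(OC(=O)C(C)(C)C)cc3)Oc2c1OC
F3 | step 8 | rac-4-[(Z)-4-(hydroxymethylidene)-8-methoxy-5,7-bis(methoxymethoxy)-3-oxochroman-2-yl]phenyl pivalate | O=C1C(c2ccc(OC(=O)C(C)(C)C)cc2)Oc2c(OC)c(OCOC)cc(OCOC)c2/C1=C/O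
F4 | step 11 | 8-methoxy-3-[(3-methylbut-2-en-1-yl)oxy]-2-{4-[(3-methylbut-2-en-1-yl)oxy]phenyl}-5,7-bis(triethylsilyloxy)-4H-chromen-4-one | COc1c(O[Si](CC)(CC)CC)cc(O[Si](CC)(CC)CC)c2c(=O)c(OCC=C(C)C)c(-c3ccc(OCC=C(C)C)cc3)oc12
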